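**Plan**
1. Feature: the target is a cis-fused 3,7-dioxabicyclo[3.3.0]octan-2-one. Its lactone oxygen O3 lies between C2(=O) and the benzylic C4, and C2 and C4 sit on the adjacent ring-fusion carbons C1 and C5 of the tetrahydrofuran ring.
2. Retrosynthesis: (a) O3 is removed (Baeyer–Villiger retron), contracting the lactone ring to a cyclobutanone with a C–C bond the target lacks. (b) Bonds C2–C1 and C4–C5 are cut together ([2+2]) to an aryl keteniminium ion and the C3=C4 alkene of a 2-aryl-2,5-dihydrofuran. (c) The aryl–C bond of the dihydrofuran is cut (Mizoroki–Heck).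
3. Forward: the tetrahydrofuran ring comes first (as its 2,5-dihydro form), the cyclobutanone ring second, ring expansion to the lactone third. Both phenols are freed last in one fluoride treatment.
4. Stereochemistry: C8 comes from the ligand-controlled Heck arylation. C1 and C5 come from addition to the face anti to the C8 aryl group. C4 comes from exo equilibration of the alpha-aryl cyclobutanone followed by retentive migration. The orientation of the cycloaddition comes from a C2-symmetric pyrrolidine on the keteniminium nitrogen.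

Key step: step 6

Assumption: the sense of induction of (2S,5S)-2,5-dimethylpyrrolidine is assigned from a quadrant model, in which the alkene substituent on the first-bonding carbon lies over the pyrrolidine alpha-carbon whose methyl group points away; if the sense is the reverse, the equally available (2R,5R)-amine takes its place with no other change.

**Step 1**
Reactants: 1 2-methoxybenzene-1,4-diol
Product: 2 4-hydroxy-3-methoxyphenyl trifluoromethanesulfonate
Conditions: Tf2O (1.0 equiv), pyridine (1.2 equiv), CH2Cl2, N2, −78 → −20 °C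
Reagents that add atoms: triflic anhydride O=S(=O)(OS(=O)(=O)C(F)(F)F)C(F)(F)F
Why: Phenol O-sulfonylation; the hydroxyl meta to the methoxy group is the less hindered one and is not hydrogen-bonded, so one equivalent of anhydride at low temperature should take it first, and the minor isomer and bis-triflate are removed by chromatography.

**Step 2**
Reactants: 2 4-hydroxy-3-methoxyphenyl trifluoromethanesulfonate
Product: 3 3-methoxy-4-{[2-(trimethylsilyl)ethoxy]carbonyloxy}phenyl trifluoromethanesulfonate
Conditions: 4-nitrophenyl 2-(trimethylsilyl)ethyl carbonate, Et3N, DMAP (cat.), CH2Cl2, rt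
Reagents that add atoms: 4-nitrophenyl 2-(trimethylsilyl)ethyl carbonate C[Si](C)(C)CCOC(=O)Oc1ccc([N+](=O)[O-])cc1
Why: Carbonate exchange (acyl transfer) driven by loss of the better leaving 4-nitrophenoxide; the electron-poor, fluoride-labile carbonate is chosen so that the later allylic benzylic C–O bond is hard to ionise.

**Step 3**
Reactants: 3 3-methoxy-4-{[2-(trimethylsilyl)ethoxy]carbonyloxy}phenyl trifluoromethanesulfonate; 4 2,3-dihydrofuran
Product: 5 4-[(2S)-2,5-dihydrofuran-2-yl]-2-methoxyphenyl 2-(trimethylsilyl)ethyl carbonate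
Conditions: Pd2(dba)3 (2.5 mol %), (R)-4-tert-butyl-2-[2-(diphenylphosphanyl)phenyl]-4,5-dihydrooxazole (6 mol %), iPr2NEt (2 equiv), 4 (5 equiv), THF, 70 °C
Reagents that add atoms: none
Why: Enantioselective intermolecular Mizoroki–Heck reaction, in which the cationic aryl-palladium species adds syn to the enol ether at C2 and the phosphinooxazoline complex releases the alkene after a single beta-hydride elimination, keeping the 2,5-dihydro isomer; the (S)-ligand is known to give (R)-2-phenyl-2,5-dihydrofuran, so the (R)-ligand should set (S) here.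

**Step 4**
Reactants: 6 (4-hydroxy-3,5-dimethoxyphenyl)acetic acid; 7 (2S,5S)-2,5-dimethylpyrrolidine
Product: 8 2-(4-hydroxy-3,5-dimethoxyphenyl)-1-[(2S,5S)-2,5-dimethylpyrrolidin-1-yl]ethan-1-one
Conditions: DIC, HOBt, CH2Cl2/DMF, 0 °C → rt
Reagents that add atoms: none
Why: Carbodiimide/HOBt amide coupling of an unhindered arylacetic acid, in which the amine outcompetes the doubly ortho-substituted phenol and the auxiliary stereocentres are untouched.

**Step 5**
Reactants: 8 2-(4-hydroxy-3,5-dimethoxyphenyl)-1-[(2S,5S)-2,5-dimethylpyrrolidin-1-yl]ethan-1-one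
Product: 9 2-[4-(tert-butyldimethylsilyloxy)-3,5-dimethoxyphenyl]-1-[(2S,5S)-2,5-dimethylpyrrolidin-1-yl]ethan-1-one
Conditions: TBSCl, imidazole, DMF, rt → 40 °C
Reagents that add atoms: tert-butyldimethylsilyl chloride CC(C)(C)[Si](C)(C)Cl
Why: Phenol silylation; the donor silyl ether is kept on this ring on purpose because it raises the migratory aptitude of the benzylic carbon in step 7 and leaves with fluoride in step 8.

**Step 6**
Reactants: 9 2-[4-(tert-butyldimethylsilyloxy)-3,5-dimethoxyphenyl]-1-[(2S,5S)-2,5-dimethylpyrrolidin-1-yl]ethan-1-one; 5 4-[(2S)-2,5-dihydrofuran-2-yl]-2-methoxyphenyl 2-(trimethylsilyl)ethyl carbonate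
Product: 13 (1R,4S,5S,7S)-7-[4-(tert-butyldimethylsilyloxy)-3,5-dimethoxyphenyl]-4-(3-methoxy-4-{[2-(trimethylsilyl)ethoxy]carbonyloxy}phenyl)-3-oxabicyclo[3.2.0]heptan-6-one (cis-fused; both aryl groups exo), via keteniminium triflate 10 (not isolated), via cyclobutaniminium triflate 11 (not isolated), via 7-endo ketone 12 (not isolated)
Conditions: 9 (1.4 equiv), Tf2O (1.5 equiv), 2,4,6-collidine (1.6 equiv), ClCH2CH2Cl, −20 °C, 20 min; add 5; 40–60 °C; then H2O, 60 °C; organic phase dried; DBU (0.1 equiv), CH2Cl2, rt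
Reagents that add atoms: water O
Why: Tf2O/collidine converts amide 9 into the aldo-keteniminium ion 10, whose central carbon is attacked by the ring alkene of 5 while the aryl-bearing, enamine-like carbon collapses on the developing cation; this is an asynchronous, alkene-suprafacial [2+2] (keteniminium–olefin cycloaddition, the cationic counterpart of the ketene–alkene cycloaddition, known for cyclopentene-type cis-alkenes also with this C2-symmetric pyrrolidine). The only ring closed is the cyclobutane, formed intermolecularly across C3=C4 of the dihydrofuran and necessarily cis-fused, so the carbonyl–C(alpha) and C(beta)–C(benzylic) bonds of the future lactone arise together. The two ring-fusion centres are set by approach to the face of the flat dihydrofuran anti to its C2 aryl group, that is by the single Heck-derived stereocentre, while the aryl-bearing C7 is expected endo from the kinetic addition and is moved to the more stable exo position by enamine/enol equilibration during hydrolysis and under DBU. The selectivity needed is orientational, because on the open face both alkene carbons carry only hydrogen: with that face fixed the two orientations build quasi-enantiomeric bicyclic cores, so the enantiofacial preference of the (2S,5S)-auxiliary becomes a regiochemical preference, reinforced by the inductive pull of the aryl- and oxygen-bearing C2, which disfavours positive charge on the neighbouring C3 and so sends the electrophilic carbon to C3 and the charge to C4. Chemoselectivity (alkene against ring oxygen, hydride loss or arene acylation) rests on preforming 10, on the non-nucleophilic collidine/triflate medium and on the electron-poor carbonate of the guaiacyl ring, which makes heterolysis of the allylic benzylic C–O bond costly.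

**Step 7**
Reactants: 13 the 7-exo cyclobutanone
Product: 14 (1S,4S,5R,8S)-4-[4-(tert-butyldimethylsilyloxy)-3,5-dimethoxyphenyl]-8-(3-methoxy-4-{[2-(trimethylsilyl)ethoxy]carbonyloxy}phenyl)-3,7-dioxabicyclo[3.3.0]octan-2-one
Conditions: mCPBA, CH2Cl2, 0 °C → rt
Reagents that add atoms: 3-chloroperbenzoic acid OOC(=O)c1cccc(Cl)c1
Why: Baeyer–Villiger oxidation driven by ring strain, in which the benzylic C7, supported by its para-silyloxyaryl group, should migrate with retention in preference to the ring-fusion C5, which is deactivated by the adjacent C–O bond, so oxygen enters between C6 and C7 and the helper C–C bond is removed.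

**Step 8**
Reactants: 14 the doubly protected furofuranone
Product: 15 (1S,4S,5R,8S)-4-(4-hydroxy-3,5-dimethoxyphenyl)-8-(4-hydroxy-3-methoxyphenyl)-3,7-dioxabicyclo[3.3.0]octan-2-one (target)
Conditions: TBAF (2.5 equiv), AcOH (3 equiv), THF, 0 °C → rt
Reagents that add atoms: none
Why: Fluoride-induced desilylation of the aryl silyl ether and beta-silyl fragmentation of the 2-(trimethylsilyl)ethyl carbonate; the acetic acid buffer keeps both phenols protonated, so no quinone methide can form from the para-hydroxybenzylic lactone C–O bond and no stereocentre is touched.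

**Compound list**
1 | 2-methoxybenzene-1,4-diol | COc1cc(O)ccc1O | starting material
2 | 4-hydroxy-3-methoxyphenyl trifluoromethanesulfonate | COc1cc(OS(=O)(=O)C(F)(F)F)ccc1O | intermediate
3 | 3-methoxy-4-{[2-(trimethylsilyl)ethoxy]carbonyloxy}phenyl trifluoromethanesulfonate | COc1cc(OS(=O)(=O)C(F)(F)F)ccc1OC(=O)OCC[Si](C)(C)C | intermediate
4 | 2,3-dihydrofuran | C1=COCC1 | starting material
5 | 4-[(2S)-2,5-dihydrofuran-2-yl]-2-methoxyphenyl 2-(trimethylsilyl)ethyl carbonate | COc1cc([C@H]2OCC=C2)ccc1OC(=O)OCC[Si](C)(C)C | intermediate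
6 | (4-hydroxy-3,5-dimethoxyphenyl)acetic acid | COc1cc(CC(=O)O)cc(OC)c1O | starting material
7 | (2S,5S)-2,5-dimethylpyrrolidine | C[C@H]1CC[C@H](C)N1 | starting material
8 | 2-(4-hydroxy-3,5-dimethoxyphenyl)-1-[(2S,5S)-2,5-dimethylpyrrolidin-1-yl]ethan-1-one | COc1cc(CC(=O)N2[C@@H](C)CC[C@@H]2C)cc(OC)c1O | intermediate
9 | 2-[4-(tert-butyldimethylsilyloxy)-3,5-dimethoxyphenyl]-1-[(2S,5S)-2,5-dimethylpyrrolidin-1-yl]ethan-1-one | COc1cc(CC(=O)N2[C@@H](C)CC[C@@H]2C)cc(OC)c1O[Si](C)(C)C(C)(C)C | intermediate
10 | aryl keteniminium triflate from 9 | COc1cc(C=C=[N+]2[C@@H](C)CC[C@@H]2C)cc(OC)c1O[Si](C)(C)C(C)(C)C.[O-]S(=O)(=O)C(F)(F)F | intermediate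
11 | cis-fused cyclobutaniminium triflate, 4-exo and 7-endo aryl groups | COc1cc([C@H]2OC[C@H]3[C@@H]2C(=[N+]2[C@@H](C)CC[C@@H]2C)[C@H]3c2cc(OC)c(O[Si](C)(C)C(C)(C)C)c(OC)c2)ccc1OC(=O)OCC[Si](C)(C)C.[O-]S(=O)(=O)C(F)(F)F | intermediate
12 | (1R,4S,5S,7R)-7-endo epimer of ketone 13 | COc1cc([C@H]2OC[C@H]3[C@@H]2C(=O)[C@H]3c2cc(OC)c(O[Si](C)(C)C(C)(C)C)c(OC)c2)ccc1OC(=O)OCC[Si](C)(C)C | intermediate
13 | (1R,4S,5S,7S)-4,7-diaryl-3-oxabicyclo[3.2.0]heptan-6-one, both aryl groups exo | COc1cc([C@H]2OC[C@H]3[C@@H]2C(=O)[C@@H]3c2cc(OC)c(O[Si](C)(C)C(C)(C)C)c(OC)c2)ccc1OC(=O)OCC[Si](C)(C)C | intermediate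
14 | (1S,4S,5R,8S)-4,8-diaryl-3,7-dioxabicyclo[3.3.0]octan-2-one, doubly protected | COc1cc([C@H]2OC[C@H]3[C@@H]2C(=O)O[C@@H]3c2cc(OC)c(O[Si](C)(C)C(C)(C)C)c(OC)c2)ccc1OC(=O)OCC[Si](C)(C)C | intermediate
15 | (1S,4S,5R,8S)-4-(4-hydroxy-3,5-dimethoxyphenyl)-8-(4-hydroxy-3-methoxyphenyl)-3,7-dioxabicyclo[3.3.0]octan-2-one | COc1cc([C@H]2OC[C@H]3[C@@H]2C(=O)O[C@@H]3c2cc(OC)c(O)c(OC)c2)ccc1O | target

Total step count: 8. Longest linear sequence: 6 steps (1, 2, 3, 6, 7, 8).

**Steps most likely to fail**

**Step 6.** The ring oxygen or the doubly activated C2–H of 5 may intercept the cation 10, leading to C–O heterolysis, a Claisen-type shift or hydride loss towards the furan. The inductively deactivated alkene may also react too slowly, or the orientation may leak.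

The fallback sets out from 9 and comes back at 14. It keeps the guaiacyl group off the alkene partner until the cycloaddition is over.
- Birch reduction of 2-furoic acid (Na, NH3) gives 2,5-dihydrofuran-2-carboxylic acid F1.
- Resolution through its 1-phenylethylammonium salt gives (S)-2,5-dihydrofuran-2-carboxylic acid F2.
- Boc2O/DMAP/tBuOH gives tert-butyl (S)-2,5-dihydrofuran-2-carboxylate F3. Its C–O bond cannot ionise, and its ester polarises the alkene in the wanted sense and shields one face.
- Ion 10 made from 9 is added to F3 as in step 6. After hydrolysis and equilibration this gives the exo,exo keto ester F4.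
- mCPBA gives the lactone ester F5, and CF3CO2H gives the lactone acid F6.
- Decarboxylative cross-coupling (Ir[dF(CF3)ppy]2(dtbbpy)PF6, NiCl2·glyme, dtbbpy, Cs2CO3, DMF, blue light) joins F6 with 4-bromo-2-methoxyphenyl 2-(trimethylsilyl)ethyl carbonate F7, which is made from 4-bromo-2-methoxyphenol and the carbonate reagent of step 2. The coupling should place the aryl group on the convex face of the alpha-oxy radical and give 14.

**Step 7.** The ring-fusion carbon may migrate in place of the benzylic one, or the peracid may attack the trialkoxyarene.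

The fallback sets out from 13 and comes back at 14. It replaces oxygen insertion by regiodefined cleavage and reclosure.
- TMSOTf/Et3N enolises towards the benzylic carbon and gives the aryl-conjugated trimethylsilyl enol ether F8.
- OsO4 (cat.)/NMO hydroxylates it from the convex face to the alpha-hydroxy ketone F9.
- NaIO4 cleaves the ketol to the cis keto acid F10.
- Hydride reduction of the aryl ketone (L-Selectride, −78 °C) followed by acid work-up lactonises the hydroxy acid to 14. The exo lactone is the less strained epimer and is separable from the other.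

**Step 3.** Turnover of the aryl triflate may be low, the double bond may migrate to the 2,3-dihydro isomer, or facial discrimination may be insufficient.

The fallback sets out from 3 and comes back at 5. It builds the ring by metathesis.
- Reductive carbonylation (Pd(OAc)2, dppp, CO, Et3SiH, Et3N, DMF) gives 4-formyl-2-methoxyphenyl 2-(trimethylsilyl)ethyl carbonate F11.
- Nozaki–Hiyama–Kishi vinylation (vinyl bromide, CrCl2, NiCl2 cat.) gives the racemic allylic alcohol F12.
- Candida antarctica lipase B with vinyl acetate leaves the (S)-allylic alcohol F13 and converts its antipode into the (R)-allylic acetate F14.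
- Ag2O/allyl bromide gives the (S)-diallyl ether F15.
- Ring-closing metathesis with the second-generation Grubbs catalyst gives 5.

**Further compounds**
F1 | step 6 | rac-2,5-dihydrofuran-2-carboxylic acid | OC(=O)C1OCC=C1
F2 | step 6 | (S)-2,5-dihydrofuran-2-carboxylic acid | OC(=O)[C@H]1OCC=C1
F3 | step 6 | tert-butyl (S)-2,5-dihydrofuran-2-carboxylate | CC(C)(C)OC(=O)[C@H]1OCC=C1
F4 | step 6 | tert-butyl 7-exo-[4-(tert-butyldimethylsilyloxy)-3,5-dimethoxyphenyl]-6-oxo-3-oxabicyclo[3.2.0]heptane-4-exo-carboxylate | CC(C)(C)OC(=O)[C@H]1OC[C@H]2[C@@H]1C(=O)[C@@H]2c1cc(OC)c(O[Si](C)(C)C(C)(C)C)c(OC)c1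
F5 | step 6 | tert-butyl 4-exo-aryl-2-oxo-3,7-dioxabicyclo[3.3.0]octane-8-exo-carboxylate | CC(C)(C)OC(=O)[C@H]1OC[C@H]2[C@@H]1C(=O)O[C@@H]2c1cc(OC)c(O[Si](C)(C)C(C)(C)C)c(OC)c1
F6 | step 6 | 4-exo-aryl-2-oxo-3,7-dioxabicyclo[3.3.0]octane-8-exo-carboxylic acid | OC(=O)[C@H]1OC[C@H]2[C@@H]1C(=O)O[C@@H]2c1cc(OC)c(O[Si](C)(C)C(C)(C)C)c(OC)c1
F7 | step 6 | 4-bromo-2-methoxyphenyl 2-(trimethylsilyl)ethyl carbonate | COc1cc(Br)ccc1OC(=O)OCC[Si](C)(C)C
F8 | step 7 | trimethylsilyl enol ether of 13 (C6=C7) | COc1cc([C@H]2OC[C@H]3[C@@H]2C(O[Si](C)(C)C)=C3c2cc(OC)c(O[Si](C)(C)C(C)(C)C)c(OC)c2)ccc1OC(=O)OCC[Si](C)(C)C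
F9 | step 7 | 7-exo-hydroxy-7-endo-aryl ketone | COc1cc([C@H]2OC[C@H]3[C@@H]2C(=O)[C@@]3(O)c2cc(OC)c(O[Si](C)(C)C(C)(C)C)c(OC)c2)ccc1OC(=O)OCC[Si](C)(C)C
F10 | step 7 | 2-aryl-4-aroyltetrahydrofuran-3-carboxylic acid (2,3-trans, 3,4-cis) | COc1cc([C@H]2OC[C@@H]([C@@H]2C(=O)O)C(=O)c2cc(OC)c(O[Si](C)(C)C(C)(C)C)c(OC)c2)ccc1OC(=O)OCC[Si](C)(C)C
F11 | step 3 | 4-formyl-2-methoxyphenyl 2-(trimethylsilyl)ethyl carbonate | COc1cc(C=O)ccc1OC(=O)OCC[Si](C)(C)C
F12 | step 3 | rac-4-(1-hydroxyprop-2-en-1-yl)-2-methoxyphenyl 2-(trimethylsilyl)ethyl carbonate | COc1cc(C(O)C=C)ccc1OC(=O)OCC[Si](C)(C)C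
F13 | step 3 | (S)-4-(1-hydroxyprop-2-en-1-yl)-2-methoxyphenyl 2-(trimethylsilyl)ethyl carbonate | COc1cc([C@@H](O)C=C)ccc1OC(=O)OCC[Si](C)(C)C
F14 | step 3 | (R)-1-aryl-prop-2-en-1-yl acetate | COc1cc([C@H](OC(C)=O)C=C)ccc1OC(=O)OCC[Si](C)(C)C
F15 | step 3 | (S)-4-[1-(allyloxy)prop-2-en-1-yl]-2-methoxyphenyl 2-(trimethylsilyl)ethyl carbonate | COc1cc([C@@H](OCC=C)C=C)ccc1OC(=O)OCC[Si](C)(C)C
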